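## Analysis of the target

The target is a C20 bis-formamide built on a cis-fused octalin (ring A, a cyclohexene with a vinylic methyl; ring B, a cyclohexane) whose ring B carries a 2,2,5-trisubstituted tetrahydrofuran (ring C). The atoms are labelled as follows and the labels are used for every intermediate: ring A is C1 (methyl-bearing alkene carbon), C2 (alkene CH), C3 and C14 (ring-fusion CH), C15, C16; ring B is C3, C4 (CH bearing ring C), C11, C12, C13 (CH3 and NHCHO), C14; ring C is C5 (quaternary, CH3 and O), C6, C7, C8 (OCH) and O10; C9 is the C(CH3)2NHCHO carbon on C8. In these labels the six stereocentres are 3R,4R,5S,8R,13R,14S: H3 and H14 are cis, H4 is anti to H3 so that ring C is equatorial on ring B, the C13 formamide lies on the face opposite to H14, and on ring C the bonds C5–C4 and C8–C9 are cis. Two centres are fully substituted, C13 (nitrogen) and C5 (oxygen); C5 lies outside the bicycle across the rotatable C4–C5 bond, and C8 lies further out still. Sensitive functions are the two secondary formamides on tertiary carbons (Lewis-basic, N–H acidic, open to hydrolysis and dehydration), the trisubstituted ring A alkene (cation chemistry under acid) and the tertiary ether. The difficulty is less the decalin than the relay of configuration from the ring fusion to C4, C5 and C8, and the nitrogen-bearing C13 next to an epimerisable ring-fusion carbon. The strategy rests on one pattern: C4 is bonded to C11 and, through C5, to O10, with the C4–C11 and C5–O10 bonds anti. This is what results when the C4 end of an (E)-C4=C5 alkene is attacked by a carbon electrophile (C11) while O10 adds to C5 from the other face.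

## Retrosynthetic reasoning

**33 to 31.** C11 is a methylene in 33. It is traced back to the carbinol 31, because an oxygen at C11 is what a carbonyl electrophile leaves behind. The forward operation is a radical deoxygenation through thiocarbonyl derivative 32; it touches no stereocentre and should tolerate formamides, alkene and ether.

**31 to 30.** In 31 the bonds C4–C11 and C5–O10 are cut together, which opens rings B and C and gives hydroxy aldehyde 30 with an (E)-C4=C5 alkene. Cutting here, and not at C3–C4 or C13–C14, leaves a ring A on which the two arms are simply cis, and turns the C4/C5 relationship into a question of alkene geometry. One operation returns two rings and the centres C4, C5 and C11 from centres already in place (C3, C14, C13, C8). The forward reaction must use the side-chain alkene rather than the ring A alkene, pass through the chair that places C5 equatorial, and close ring C before the C5 cation loses a proton.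

**30 to 27.** The aldehyde is held at the ester level and the C8 carbinol at the ketone level for as long as possible. 30 comes from diol 29 by selective oxidation of the primary alcohol, 29 from hydroxy ester 28 by ester reduction, and 28 from ketone 27 by enantioselective reduction, which sets C8 under reagent control. Keeping C8 as a ketone until both nitrogens are formylated means no γ-hydroxy alkene is exposed to acid.

**27 to 20 and 23.** The C6–C7 bond is cut next to the ketone. This gives allylic bromide 20 and the stabilised enolate of β-keto ester 23, which carries C7–C9 and the second nitrogen. The soft enolate tolerates the ester and the acidic N–H of 20; the extra carboxyl on C7 in 24 leaves in the same acid treatment that frees both amines (25, 26), and both are formylated together.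

**20 to 15 and 16.** Bromide 20 is the activated form of silyl ether 17 (through alcohol 18 and mesylate 19). In 17 the C12–C13 bond is cut as a Mannich retron, giving N-sulfinyl ketimine 15 and methyl acetate 16. The sulfinyl group of 14 carries the stereochemical information for C13, and the ester is the latent C11 aldehyde. Ketimine 15 comes from methyl ketone 13 and sulfinamide 14.

**13 to 7 and 10.** Ketone 13 is taken back through Weinreb amide 12 to imide 11. In 11 the bonds C3–C14 and C15–C16 are cut as a Diels–Alder retron. The methyl on C1 and the alkenyl arm on C3 both direct the acyl-bearing carbon of acrylimide 10 to C3, the endo rule gives the cis arrangement, and the auxiliary gives the absolute configuration. The arm alkene is already present in triene 7, so no epimerisable aldehyde ever sits on C3.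

**Building blocks.** Triene 7 is the silyl ether of trienol 6, from ester 5, made by two Wittig olefinations from 1 with ylides 2 and 4 (through dienal 3). Acrylimide 10 comes from 8 and 9, and β-keto ester 23 from 21 and 22.

## Alternatives that were turned down

**Alternative 1:** Ring A is disconnected at C2–C3 and C14–C15, so that it is built last onto a ring B dienone. In the forward sense one of the two enone double bonds of the prochiral dienone A1 undergoes a catalytic, desymmetrising Diels–Alder reaction with the oxygenated diene A2 under a chiral boron Lewis acid; acidic work-up gives dione A3. In its favour, three stereocentres (C3, C14, C13) arise by catalysis from an achiral dienone, the cis fusion is inherent in the cycloaddition, and nitrogen sits on C13 from the start. On the C13 problem it is stronger than the chosen route, which needs an auxiliary and a sulfinyl group. Against it, A3 carries three functions the target lacks (C16 ketone, C11=C12 alkene, N-acetyl) and nothing at C4 but a carbonyl. The C4–C5 bond to a fully substituted carbon, and the configurations at C4, C5 and C8, would have to come from addition to a hindered ketone followed by stereocontrolled deoxygenation at C4. The diene must also distinguish the NHAc face from the CH3 face at a quaternary carbon, and exchanging acetyl for formyl on a tertiary carbinamine needs forcing hydrolysis. The chosen strategy gives up the catalytic entry but settles the C4/C5 relationship stereospecifically and leaves a single surplus hydroxyl.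

**Alternative 2:** The ring-fusion bond C3–C14 and the C13–N bond are cut, opening both carbocycles to a ten-membered ring. In the forward sense the tertiary allylic alcohol of dienol A4 is ionised by a Lewis acid, the C13=C14 alkene attacks the allyl cation across the ring, and a silyl azide captures the C13 cation to give bis-azide A5. In its favour, two rings, the ring fusion and a C–N bond form in one step, both nitrogens are then processed identically, and no oxygen remains to be removed. It is stronger than the chosen route in redox economy after the key step. Against it, A4 is a (Z,Z)-cyclodecadiene that already carries ring C and C4, so a long medium-ring synthesis precedes the key step. The outcome then depends on ring conformation alone: cis or trans fusion, which allyl terminus bonds, and which face of an open tertiary cation the azide takes, with elimination and allylic azide scrambling as competitors. The chosen strategy sets C13 earlier under reagent control and closes a six-membered ring through a chair, which is easier to predict than a transannular event.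

**Alternative 3:** The C13–C14 bond is cut with an α-amino ketone as retron, and ring B is contracted to a cyclopentane. In the forward sense imine A6 is heated, the ring-fusion carbon C14 shifts from the carbinol carbon C12 to the imine carbon C13, and the ring-expanded amino ketone A7 results. In its favour, the shift is suprafacial and stereospecific, so C13 follows from a carbinol configuration, and no addition to a ketimine next to an epimerisable centre is needed. On C13 it is stronger than the chosen route. Against it, either ring bond at the carbinol carbon may migrate, the C12 ketone and the benzyl-type group must be removed afterwards (four or more steps), and A6 already needs C4, C5 and C8 in place. The relationship on which the chosen strategy spends its key step is left unsolved, whereas the chosen key step is followed by one deoxygenation only.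

Key step: step 19

Assumption: the sense of addition to N-sulfinyl ketimine 15 is taken from the chelated six-membered transition-state model, by which (S)-sulfur leads to 13R; if the addition followed the opposite sense, the enantiomeric sulfinamide would be used in step 9.

## Route

Step 1
Reactants: 1 methacrolein; 2 (triphenylphosphoranylidene)acetaldehyde
Product: 3 (2E)-4-methylpenta-2,4-dienal
Conditions: 1 (1.5 equiv), toluene, 80 °C
Reagents that add atoms: none
Why: Wittig olefination with a formyl-stabilised ylide, which should give the E enal; the excess of the unhindered methacrolein keeps the product from being homologated a second time.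

Step 2
Reactants: 3 (2E)-4-methylpenta-2,4-dienal; 4 ethyl 2-(triphenylphosphoranylidene)propanoate
Product: 5 ethyl (2E,4E)-2,6-dimethylhepta-2,4,6-trienoate
Conditions: CH2Cl2, 0 °C → rt
Reagents that add atoms: none
Why: Wittig olefination with an α-methyl ester-stabilised ylide, which reliably gives the E trisubstituted enoate; the existing E alkene is untouched.

Step 3
Reactants: 5 ethyl (2E,4E)-2,6-dimethylhepta-2,4,6-trienoate
Product: 6 (2E,4E)-2,6-dimethylhepta-2,4,6-trien-1-ol
Conditions: iBu2AlH (2.3 equiv), CH2Cl2, −78 °C; aq. KNaC4H4O6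
Reagents that add atoms: none
Why: 1,2-reduction of a conjugated ester by a dialkylaluminium hydride; no conjugate reduction is expected at low temperature.

Step 4
Reactants: 6 (2E,4E)-2,6-dimethylhepta-2,4,6-trien-1-ol
Product: 7 tert-butyl{[(2E,4E)-2,6-dimethylhepta-2,4,6-trien-1-yl]oxy}dimethylsilane
Conditions: tBuMe2SiCl, imidazole, DMF, 0 °C → rt
Reagents that add atoms: tert-butyldimethylsilyl chloride, CC(C)(C)[Si](C)(C)Cl
Why: standard silylation of a primary allylic alcohol; the silyl ether has no acidic proton and should survive the aluminium, magnesium and titanium reagents of steps 6–10.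

Step 5
Reactants: 8 (4R)-4-benzyl-1,3-oxazolidin-2-one; 9 acryloyl chloride
Product: 10 (4R)-3-acryloyl-4-benzyl-1,3-oxazolidin-2-one
Conditions: Et3N, LiCl, THF, −20 °C → rt
Reagents that add atoms: none
Why: N-acylation of the oxazolidinone under mild lithium chloride/amine conditions, which avoid the anionic polymerisation seen with strong bases.

Step 6
Reactants: 7 tert-butyl{[(2E,4E)-2,6-dimethylhepta-2,4,6-trien-1-yl]oxy}dimethylsilane; 10 (4R)-3-acryloyl-4-benzyl-1,3-oxazolidin-2-one
Product: 11 (4R)-4-benzyl-3-{[(1S,2S)-2-[(1E)-3-(tert-butyldimethylsilyloxy)-2-methylprop-1-en-1-yl]-4-methylcyclohex-3-en-1-yl]carbonyl}-1,3-oxazolidin-2-one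
Conditions: Et2AlCl (1.4 equiv), 7 (1.5 equiv), CH2Cl2, −78 °C; then 1 M HCl
Reagents that add atoms: none
Why: auxiliary-controlled Diels–Alder reaction: the chelated s-cis acrylimide is attacked on the face opposite the benzyl group, endo, which sets C14 (S) and C3 cis to it. The C1 methyl ("para") and the alkenyl arm ("ortho") both direct the acyl-bearing carbon to C3. Only the terminal diene of 7 can reach the s-cis conformation, since the other diene unit has a cis methyl on its terminus.

Step 7
Reactants: 11 Diels–Alder imide
Product: 12 (1S,2S)-2-[(1E)-3-(tert-butyldimethylsilyloxy)-2-methylprop-1-en-1-yl]-N-methoxy-N,4-dimethylcyclohex-3-ene-1-carboxamide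
Conditions: AlMe3, MeNH(OMe)·HCl, CH2Cl2, 0 °C → rt
Reagents that add atoms: N,O-dimethylhydroxylamine hydrochloride, CNOC.Cl
Why: aluminium amide transamination of the N-acyloxazolidinone gives the Weinreb amide and returns the auxiliary; the conditions are not basic enough to epimerise C14.

Step 8
Reactants: 12 Weinreb amide
Product: 13 1-[(1S,2S)-2-[(1E)-3-(tert-butyldimethylsilyloxy)-2-methylprop-1-en-1-yl]-4-methylcyclohex-3-en-1-yl]ethan-1-one
Conditions: MeMgBr, THF, 0 °C; aq. NH4Cl
Reagents that add atoms: methylmagnesium bromide, C[Mg]Br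
Why: Weinreb ketone synthesis; the chelated tetrahedral intermediate prevents over-addition and the ketone is only released on mild acidic work-up, so the cis C3/C14 relationship should be kept.

Step 9
Reactants: 13 methyl ketone; 14 (S)-2-methylpropane-2-sulfinamide
Product: 15 (S)-N-{(1E)-1-[(1S,2S)-2-[(1E)-3-(tert-butyldimethylsilyloxy)-2-methylprop-1-en-1-yl]-4-methylcyclohex-3-en-1-yl]ethylidene}-2-methylpropane-2-sulfinamide
Conditions: Ti(OEt)4 (3 equiv), THF, 50 °C
Reagents that add atoms: none
Why: titanium alkoxide-mediated condensation (Ellman ketimine synthesis) gives the E ketimine with sulfur anti to the ring. Tautomerisation toward C14 would give a tetrasubstituted, strained ene-sulfinamide and is expected to be slow; the temperature is kept moderate so that the tertiary C14–H is not exchanged.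

Step 10
Reactants: 15 N-sulfinyl ketimine; 16 methyl acetate
Product: 17 methyl (3R)-3-[(1S,2S)-2-[(1E)-3-(tert-butyldimethylsilyloxy)-2-methylprop-1-en-1-yl]-4-methylcyclohex-3-en-1-yl]-3-{[(S)-tert-butylsulfinyl]amino}butanoate
Conditions: iPr2NLi, THF, −78 °C; ClTi(OiPr)3 (2 equiv per enolate); then 15, −78 °C
Reagents that add atoms: none
Why: Mannich-type addition of the titanium enolate of methyl acetate to the N-sulfinyl ketimine through a closed, chelated six-membered transition state; with (S)-sulfur the enolate should reach the face of the E ketimine that gives 13R. The ester is the masked C11 aldehyde.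

Step 11
Reactants: 17 β-sulfinamido ester
Product: 18 methyl (3R)-3-{[(S)-tert-butylsulfinyl]amino}-3-[(1S,2S)-2-[(1E)-3-hydroxy-2-methylprop-1-en-1-yl]-4-methylcyclohex-3-en-1-yl]butanoate
Conditions: Bu4NF, AcOH, THF, 0 °C → rt
Reagents that add atoms: none
Why: fluoride cleavage of the primary silyl ether; acetic acid buffering keeps the β-amino ester from base-induced retro-Mannich or lactam formation.

Step 12
Reactants: 18 allylic alcohol
Product: 20 methyl (3R)-3-[(1S,2S)-2-[(1E)-3-bromo-2-methylprop-1-en-1-yl]-4-methylcyclohex-3-en-1-yl]-3-{[(S)-tert-butylsulfinyl]amino}butanoate, via allylic mesylate 19 (not isolated)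
Conditions: MeSO2Cl, Et3N, CH2Cl2, −40 °C; then LiBr, THF, 0 °C
Reagents that add atoms: lithium bromide, [Li+].[Br-]
Why: mesylation of the primary allylic alcohol and SN2 displacement by bromide, the usual way to E allylic bromides without acid; the hindered sulfinamide N–H should not be sulfonylated and the alkene geometry is kept.

Step 13
Reactants: 21 N-(tert-butoxycarbonyl)-2-aminoisobutyric acid; 22 3-tert-butoxy-3-oxopropanoic acid
Product: 23 tert-butyl 4-[(tert-butoxycarbonyl)amino]-4-methyl-3-oxopentanoate
Conditions: 1,1'-carbonyldiimidazole, THF, rt; then 22, MgCl2, Et3N, THF, rt → 45 °C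
Reagents that add atoms: none
Why: Masamune–Brooks homologation: the acyl imidazolide is C-acylated by the magnesium salt of the malonate half-ester, and decarboxylation gives the β-keto ester.

Step 14
Reactants: 20 allylic bromide; 23 β-keto ester
Product: 24 methyl (3R)-3-[(1S,2S)-2-{(1E)-4-(tert-butoxycarbonyl)-6-[(tert-butoxycarbonyl)amino]-2,6-dimethyl-5-oxohept-1-en-1-yl}-4-methylcyclohex-3-en-1-yl]-3-{[(S)-tert-butylsulfinyl]amino}butanoate (both C7 epimers)
Conditions: 23 (2 equiv), NaH (1.9 equiv), THF–DMF, 0 °C; then 20, 0 °C → rt
Reagents that add atoms: none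
Why: C-alkylation of a stabilised β-keto ester enolate by a primary allylic bromide (SN2 at C6, not SN2'). The enolate is too weak a base to deprotonate the methyl ester or the sulfinamide, and the C7 centre is lost again in step 15.

Step 15
Reactants: 24 alkylated β-keto ester
Product: 27 methyl (3R)-3-formamido-3-[(1S,2S)-2-[(1E)-6-formamido-2,6-dimethyl-5-oxohept-1-en-1-yl]-4-methylcyclohex-3-en-1-yl]butanoate, via β-keto acid bis(ammonium chloride) 25 (not isolated), via diamine dihydrochloride 26 (not isolated)
Conditions: HCl (4 M in 1,4-dioxane), MeOH, 0 °C → rt, then 45 °C; evaporate; HCO2Ac, Et3N, CH2Cl2, −20 °C → rt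
Reagents that add atoms: acetic formic anhydride, CC(=O)OC=O
Why: anhydrous acid removes the sulfinyl group, the carbamate and the tert-butyl ester, and the β-keto acid decarboxylates on warming. The mixed anhydride then formylates both tert-alkylamines (formyl transfer is faster than acetyl transfer). C8 is still a ketone here, so no hydroxy alkene is exposed to acid.

Step 16
Reactants: 27 keto ester bis-formamide
Product: 28 methyl (3R)-3-formamido-3-[(1S,2S)-2-[(1E,5R)-6-formamido-5-hydroxy-2,6-dimethylhept-1-en-1-yl]-4-methylcyclohex-3-en-1-yl]butanoate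
Conditions: (S)-2-methyl-CBS-oxazaborolidine [(3aS)-1-methyl-3,3-diphenyltetrahydro-1H,3H-pyrrolo[1,2-c][1,3,2]oxazaborole] (0.3 equiv), BH3·SMe2, THF, −20 °C
Reagents that add atoms: none
Why: Corey–Bakshi–Shibata reduction: the tert-alkyl carbon C9 acts as the large group and C7 as the small one, so the (S)-catalyst should give 8R, as with pinacolone-type ketones. At this temperature the ester, formamides and trisubstituted alkenes should react much more slowly than the catalysed ketone reduction.

Step 17
Reactants: 28 hydroxy ester
Product: 29 N-{(2R)-2-[(1S,2S)-2-[(1E,5R)-6-formamido-5-hydroxy-2,6-dimethylhept-1-en-1-yl]-4-methylcyclohex-3-en-1-yl]-4-hydroxybutan-2-yl}formamide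
Conditions: LiBH4, MeOH (1 equiv), THF, 0 °C → rt
Reagents that add atoms: none
Why: borohydride reduction of the methyl ester to the primary alcohol; secondary formamides and isolated alkenes are not reduced by this reagent.

Step 18
Reactants: 29 diol
Product: 30 N-{(2R)-2-[(1S,2S)-2-[(1E,5R)-6-formamido-5-hydroxy-2,6-dimethylhept-1-en-1-yl]-4-methylcyclohex-3-en-1-yl]-4-oxobutan-2-yl}formamide
Conditions: 2,2,6,6-tetramethylpiperidin-1-oxyl (0.1 equiv), PhI(OAc)2, CH2Cl2, 0 °C → rt
Reagents that add atoms: none
Why: oxoammonium-catalysed oxidation, selective for the primary alcohol over the hindered secondary C8 carbinol next to a quaternary carbon; it stops at the aldehyde under anhydrous conditions. The aldehyde is used at once.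

Step 19
Reactants: 30 hydroxy alkene aldehyde
Product: 31 N-{2-[(2R,5S)-5-[(1S,2S,4R,4aS,8aR)-4-formamido-2-hydroxy-4,7-dimethyl-1,2,3,4,4a,5,6,8a-octahydronaphthalen-1-yl]-5-methyloxolan-2-yl]propan-2-yl}formamide (C11 carbinol of the target skeleton)
Conditions: Me2AlCl (4.5 equiv), CH2Cl2, −78 → −30 °C; aq. KNaC4H4O6
Reagents that add atoms: none
Why: Prins cyclisation terminated by hydroxyl capture: the Lewis acid first turns the C8 hydroxyl into its aluminium alkoxide (methane is lost), saturates the two formamides and then activates the aldehyde. C4 of the (E)-alkene attacks C11 through a chair in which the C3–C2 bond, C5 and the complexed oxygen are equatorial and C13 carries its formamide equatorial and its methyl axial; this closes ring B with the alkene exocyclic to the new six-membered ring. As charge builds at C5, O10 adds from the face opposite the new C4–C11 bond in a 5-exo closure, giving ring C. The closest known reactions are the Lewis acid-promoted cyclisation of citronellal-type unsaturated aldehydes, whose cation can be intercepted by oxygen nucleophiles (citronellal to p-menthane-3,8-diol), and hydroxyl-terminated cation–olefin cyclisations. C4 is set by the chair with the alkenyl carbon equatorial (H4 anti to H3), C5 by anti addition across the E alkene, which is stereospecific as long as the capture is concerted with or faster than rotation, and C11 by the equatorial position of the complexed oxygen, which is of no consequence since C11 is deoxygenated. Three selectivities are needed: the side-chain alkene must react rather than the ring A alkene, the chair with C5 equatorial must win, and ring C closure must outrun loss of a proton to the neighbouring aluminium alkoxide. The first is secured by the quaternary C13, which sits equatorial on ring A, whereas the bridged bicyclo[3.3.1]nonane mode known for limonene-derived aldehydes needs it axial. The other two are secured by the equatorial preference of the arm and by the two-carbon tether that holds O10 behind C5.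

Step 20
Reactants: 31 hydroxy decalin
Product: 32 O-[(1S,2S,4R,4aS,8aR)-4-formamido-1-{(2S,5R)-5-(2-formamidopropan-2-yl)-2-methyloxolan-2-yl}-4,7-dimethyl-1,2,3,4,4a,5,6,8a-octahydronaphthalen-2-yl] 1H-imidazole-1-carbothioate
Conditions: 1,1'-thiocarbonyldiimidazole, 4-(dimethylamino)pyridine (cat.), ClCH2CH2Cl, 70 °C
Reagents that add atoms: 1,1'-thiocarbonyldiimidazole, S=C(n1ccnc1)n1ccnc1
Why: O-thioacylation of the equatorial secondary alcohol (first stage of the Barton–McCombie deoxygenation); the formamide N–H groups are too weakly nucleophilic to compete.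

Step 21
Reactants: 32 thiocarbonylimidazolide
Product: 33 N-{2-[(2R,5S)-5-[(1R,4R,4aS,8aR)-4-formamido-4,7-dimethyl-1,2,3,4,4a,5,6,8a-octahydronaphthalen-1-yl]-5-methyloxolan-2-yl]propan-2-yl}formamide (target)
Conditions: Bu3SnH, 2,2'-azobis(2-methylpropionitrile) (cat.), toluene, 100 °C
Reagents that add atoms: none
Why: Barton–McCombie radical deoxygenation: the stannyl radical adds to sulfur, β-scission gives the secondary C11 radical, which takes hydrogen from the stannane. No stereocentre is involved, and the radical has only 4-exo or 5-endo paths to the ring A alkene, so cyclisation should not compete.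

## Compound list

1 | methacrolein (2-methylprop-2-enal) | CC(=C)C=O | starting material
2 | (triphenylphosphoranylidene)acetaldehyde | O=CC=P(c1ccccc1)(c1ccccc1)c1ccccc1 | starting material
3 | (2E)-4-methylpenta-2,4-dienal | CC(=C)/C=C/C=O | intermediate
4 | ethyl 2-(triphenylphosphoranylidene)propanoate | CCOC(=O)C(C)=P(c1ccccc1)(c1ccccc1)c1ccccc1 | starting material
5 | ethyl (2E,4E)-2,6-dimethylhepta-2,4,6-trienoate | CCOC(=O)/C(C)=C/C=C/C(C)=C | intermediate
6 | (2E,4E)-2,6-dimethylhepta-2,4,6-trien-1-ol | OC/C(C)=C/C=C/C(C)=C | intermediate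
7 | tert-butyl{[(2E,4E)-2,6-dimethylhepta-2,4,6-trien-1-yl]oxy}dimethylsilane | CC(C)(C)[Si](C)(C)OC/C(C)=C/C=C/C(C)=C | intermediate
8 | (4R)-4-benzyl-1,3-oxazolidin-2-one | O=C1N[C@H](Cc2ccccc2)CO1 | starting material
9 | acryloyl chloride | C=CC(Cl)=O | starting material
10 | (4R)-3-acryloyl-4-benzyl-1,3-oxazolidin-2-one | C=CC(=O)N1[C@H](Cc2ccccc2)COC1=O | intermediate
11 | (4R)-4-benzyl-3-{[(1S,2S)-2-[(1E)-3-(tert-butyldimethylsilyloxy)-2-methylprop-1-en-1-yl]-4-methylcyclohex-3-en-1-yl]carbonyl}-1,3-oxazolidin-2-one | CC1=C[C@@H](/C=C(\C)CO[Si](C)(C)C(C)(C)C)[C@@H](C(=O)N2[C@H](Cc3ccccc3)COC2=O)CC1 | intermediate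
12 | (1S,2S)-2-[(1E)-3-(tert-butyldimethylsilyloxy)-2-methylprop-1-en-1-yl]-N-methoxy-N,4-dimethylcyclohex-3-ene-1-carboxamide | CC1=C[C@@H](/C=C(\C)CO[Si](C)(C)C(C)(C)C)[C@@H](C(=O)N(C)OC)CC1 | intermediate
13 | 1-[(1S,2S)-2-[(1E)-3-(tert-butyldimethylsilyloxy)-2-methylprop-1-en-1-yl]-4-methylcyclohex-3-en-1-yl]ethan-1-one | CC1=C[C@@H](/C=C(\C)CO[Si](C)(C)C(C)(C)C)[C@@H](C(C)=O)CC1 | intermediate
14 | (S)-2-methylpropane-2-sulfinamide | CC(C)(C)[S@@](N)=O | starting material
15 | (S)-N-{(1E)-1-[(1S,2S)-2-[(1E)-3-(tert-butyldimethylsilyloxy)-2-methylprop-1-en-1-yl]-4-methylcyclohex-3-en-1-yl]ethylidene}-2-methylpropane-2-sulfinamide | CC1=C[C@@H](/C=C(\C)CO[Si](C)(C)C(C)(C)C)[C@@H](/C(C)=N/[S@@](=O)C(C)(C)C)CC1 | intermediate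
16 | methyl acetate | COC(C)=O | starting material
17 | methyl (3R)-3-[(1S,2S)-2-[(1E)-3-(tert-butyldimethylsilyloxy)-2-methylprop-1-en-1-yl]-4-methylcyclohex-3-en-1-yl]-3-{[(S)-tert-butylsulfinyl]amino}butanoate | CC1=C[C@@H](/C=C(\C)CO[Si](C)(C)C(C)(C)C)[C@@H]([C@](C)(N[S@@](=O)C(C)(C)C)CC(=O)OC)CC1 | intermediate
18 | methyl (3R)-3-{[(S)-tert-butylsulfinyl]amino}-3-[(1S,2S)-2-[(1E)-3-hydroxy-2-methylprop-1-en-1-yl]-4-methylcyclohex-3-en-1-yl]butanoate | CC1=C[C@@H](/C=C(\C)CO)[C@@H]([C@](C)(N[S@@](=O)C(C)(C)C)CC(=O)OC)CC1 | intermediate
19 | allylic mesylate of 18 (formed and used in the flask in step 12) | CC1=C[C@@H](/C=C(\C)COS(C)(=O)=O)[C@@H]([C@](C)(N[S@@](=O)C(C)(C)C)CC(=O)OC)CC1 | intermediate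
20 | methyl (3R)-3-[(1S,2S)-2-[(1E)-3-bromo-2-methylprop-1-en-1-yl]-4-methylcyclohex-3-en-1-yl]-3-{[(S)-tert-butylsulfinyl]amino}butanoate | CC1=C[C@@H](/C=C(\C)CBr)[C@@H]([C@](C)(N[S@@](=O)C(C)(C)C)CC(=O)OC)CC1 | intermediate
21 | N-(tert-butoxycarbonyl)-2-aminoisobutyric acid | CC(C)(NC(=O)OC(C)(C)C)C(=O)O | starting material
22 | 3-tert-butoxy-3-oxopropanoic acid (mono-tert-butyl malonate) | CC(C)(C)OC(=O)CC(=O)O | starting material
23 | tert-butyl 4-[(tert-butoxycarbonyl)amino]-4-methyl-3-oxopentanoate | CC(C)(C)OC(=O)CC(=O)C(C)(C)NC(=O)OC(C)(C)C | intermediate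
24 | methyl (3R)-3-[(1S,2S)-2-{(1E)-4-(tert-butoxycarbonyl)-6-[(tert-butoxycarbonyl)amino]-2,6-dimethyl-5-oxohept-1-en-1-yl}-4-methylcyclohex-3-en-1-yl]-3-{[(S)-tert-butylsulfinyl]amino}butanoate (both C7 epimers) | CC1=C[C@@H](/C=C(\C)CC(C(=O)OC(C)(C)C)C(=O)C(C)(C)NC(=O)OC(C)(C)C)[C@@H]([C@](C)(N[S@@](=O)C(C)(C)C)CC(=O)OC)CC1 | intermediate
25 | β-keto acid bis(ammonium chloride) from 24 (formed and used in the flask in step 15) | CC1=C[C@@H](/C=C(\C)CC(C(=O)O)C(=O)C(C)(C)N)[C@@H]([C@](C)(N)CC(=O)OC)CC1.Cl.Cl | intermediate
26 | methyl (3R)-3-amino-3-[(1S,2S)-2-[(1E)-6-amino-2,6-dimethyl-5-oxohept-1-en-1-yl]-4-methylcyclohex-3-en-1-yl]butanoate dihydrochloride (formed and used in the flask in step 15) | CC1=C[C@@H](/C=C(\C)CCC(=O)C(C)(C)N)[C@@H]([C@](C)(N)CC(=O)OC)CC1.Cl.Cl | intermediate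
27 | methyl (3R)-3-formamido-3-[(1S,2S)-2-[(1E)-6-formamido-2,6-dimethyl-5-oxohept-1-en-1-yl]-4-methylcyclohex-3-en-1-yl]butanoate | CC1=C[C@@H](/C=C(\C)CCC(=O)C(C)(C)NC=O)[C@@H]([C@](C)(NC=O)CC(=O)OC)CC1 | intermediate
28 | methyl (3R)-3-formamido-3-[(1S,2S)-2-[(1E,5R)-6-formamido-5-hydroxy-2,6-dimethylhept-1-en-1-yl]-4-methylcyclohex-3-en-1-yl]butanoate | CC1=C[C@@H](/C=C(\C)CC[C@@H](O)C(C)(C)NC=O)[C@@H]([C@](C)(NC=O)CC(=O)OC)CC1 | intermediate
29 | N-{(2R)-2-[(1S,2S)-2-[(1E,5R)-6-formamido-5-hydroxy-2,6-dimethylhept-1-en-1-yl]-4-methylcyclohex-3-en-1-yl]-4-hydroxybutan-2-yl}formamide | CC1=C[C@@H](/C=C(\C)CC[C@@H](O)C(C)(C)NC=O)[C@@H]([C@](C)(NC=O)CCO)CC1 | intermediate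
30 | N-{(2R)-2-[(1S,2S)-2-[(1E,5R)-6-formamido-5-hydroxy-2,6-dimethylhept-1-en-1-yl]-4-methylcyclohex-3-en-1-yl]-4-oxobutan-2-yl}formamide | CC1=C[C@@H](/C=C(\C)CC[C@@H](O)C(C)(C)NC=O)[C@@H]([C@](C)(NC=O)CC=O)CC1 | intermediate
31 | N-{2-[(2R,5S)-5-[(1S,2S,4R,4aS,8aR)-4-formamido-2-hydroxy-4,7-dimethyl-1,2,3,4,4a,5,6,8a-octahydronaphthalen-1-yl]-5-methyloxolan-2-yl]propan-2-yl}formamide | CC1=C[C@H]2[C@H]([C@]3(C)CC[C@H](C(C)(C)NC=O)O3)[C@@H](O)C[C@@](C)(NC=O)[C@H]2CC1 | intermediate
32 | O-[(1S,2S,4R,4aS,8aR)-4-formamido-1-{(2S,5R)-5-(2-formamidopropan-2-yl)-2-methyloxolan-2-yl}-4,7-dimethyl-1,2,3,4,4a,5,6,8a-octahydronaphthalen-2-yl] 1H-imidazole-1-carbothioate | CC1=C[C@H]2[C@H]([C@]3(C)CC[C@H](C(C)(C)NC=O)O3)[C@@H](OC(=S)n4ccnc4)C[C@@](C)(NC=O)[C@H]2CC1 | intermediate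
33 | N-{2-[(2R,5S)-5-[(1R,4R,4aS,8aR)-4-formamido-4,7-dimethyl-1,2,3,4,4a,5,6,8a-octahydronaphthalen-1-yl]-5-methyloxolan-2-yl]propan-2-yl}formamide (CNP0173819.1) | CC1=C[C@H]2[C@H]([C@]3(C)CC[C@H](C(C)(C)NC=O)O3)CC[C@@](C)(NC=O)[C@H]2CC1 | target

## Step count and least certain steps

Total step count: 21. Longest linear sequence: 19 steps (steps 1–4, 6–12 and 14–21); steps 5 and 13 make the side fragments 10 and 23.

**Step 19 (key step).** The most likely deviation is that, after the C4–C11 bond has formed, the developing C5 cation loses a proton from the C5 methyl or from C6 to the neighbouring aluminium alkoxide (the carbonyl-ene outcome) before O10 closes ring C, because the alkoxide is held next to the cation whereas the hydroxyl chain has to fold. Two lesser deviations are attack of the ring A alkene on the aldehyde (the bridged mode) and reversible ionisation of the new tertiary ether under the Lewis acid, which would erode C5. The fallback removes the internal base by changing the initiator from a Lewis acid-bound aldehyde to an oxocarbenium ion. Aldehyde 30 would be converted with propane-1,3-diol and pyridinium tosylate into its 1,3-dioxane acetal F1. Treatment with SnCl4 in CH2Cl2 at −78 °C (acetal-initiated cation–olefin cyclisation with the same chair and the same anti capture by O10) should give the 3-hydroxypropyl ether of the cyclised carbinol F2. Oxidation of its primary alcohol with Dess–Martin periodinane gives the 3-oxopropyl ether F3, and β-elimination with piperidinium acetate releases the carbinol, which rejoins the route at 31.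

**Step 10.** The ketimine is flanked by a ring carbon that carries a cis neighbour, so the titanium enolate may add slowly or reversibly. Any loss of the cis relationship at C14 while ketimine 15 is formed and handled in step 9 would also show here as a mixture of diastereomers, and the ring stereocentres may oppose the sulfinyl group in face selection. The fallback replaces the acetate enolate by a smaller, irreversible nucleophile and makes C11 by hydroboration instead of ester reduction. From 15, vinyllithium with AlMe3 in toluene at −78 °C (same chelated model, same face) should give the vinyl sulfinamide F4. The operations of steps 11, 12, 14, 15 and 16 then give in turn the allylic alcohol F5, the mesylate F6, the allylic bromide F7, the alkylated β-keto ester F8 (from 23), the β-keto acid bis(ammonium chloride) F9, the diamine dihydrochloride F10, the keto bis-formamide F11 and the (8R)-hydroxy bis-formamide F12. Hydroboration of the vinyl group of F12 with 9-borabicyclo[3.3.1]nonane, which leaves trisubstituted alkenes alone, and oxidation with NaBO3·4H2O give the diol, which rejoins the route at 29.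

**Step 16.** The two groups on the C8 carbonyl are both bulky or polar (a tert-alkyl carbon bearing a formamide, and a chain), and the formamides can bind borane, so enantioface selection may be poor. The resulting C8 epimers would differ only at a remote centre and would be hard to separate. The fallback sets C8 on a small fragment before the union. Acid 21, activated with 1,1'-carbonyldiimidazole, is acylated by lithiated methyl phenyl sulfone to give β-keto sulfone F13. Hydrogenation with RuCl2[(S)-2,2'-bis(diphenylphosphino)-1,1'-binaphthyl] (sense assigned by analogy with β-keto esters) gives the (S)-β-hydroxy sulfone F14, whose enantiopurity can be raised by crystallisation. Its trianion (BuLi, 3 equiv) is alkylated by bromide 20 to give the C7-sulfonyl hydroxy carbamate F15. Sodium amalgam (Na/Hg, Na2HPO4, MeOH) removes the sulfonyl group to give the (8R)-hydroxy carbamate F16. HCl in MeOH–dioxane at 0 °C then frees both amines as the hydroxy diamine dihydrochloride F17, and N-selective formylation with acetic formic anhydride rejoins the route at 28.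

**Step 7.** The acyl carbonyl of 11 is crowded by the cis arm, so the aluminium amide may open the oxazolidinone ring at its own carbonyl instead of transferring the acyl group. The fallback is hydrolysis followed by organolithium addition: LiOH/H2O2 in THF–water, which is selective for the exocyclic carbonyl even in hindered imides, gives the carboxylic acid F18, and MeLi (2.2 equiv, Et2O, 0 °C; Me3SiCl quench) converts the lithium carboxylate into the methyl ketone, which rejoins the route at 13.

## Further compounds

F1 | step 19 | N-{(2R)-1-(1,3-dioxan-2-yl)-2-[(1S,2S)-2-[(1E,5R)-6-formamido-5-hydroxy-2,6-dimethylhept-1-en-1-yl]-4-methylcyclohex-3-en-1-yl]propan-2-yl}formamide | CC1=C[C@@H](/C=C(\C)CC[C@@H](O)C(C)(C)NC=O)[C@@H]([C@](C)(NC=O)CC2OCCCO2)CC1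
F2 | step 19 | 3-hydroxypropyl ether of 31 at the C11 oxygen | CC1=C[C@H]2[C@H]([C@]3(C)CC[C@H](C(C)(C)NC=O)O3)[C@@H](OCCCO)C[C@@](C)(NC=O)[C@H]2CC1
F3 | step 19 | 3-oxopropyl ether of 31 at the C11 oxygen | CC1=C[C@H]2[C@H]([C@]3(C)CC[C@H](C(C)(C)NC=O)O3)[C@@H](OCCC=O)C[C@@](C)(NC=O)[C@H]2CC1
F4 | step 10 | (S)-N-{(2R)-2-[(1S,2S)-2-[(1E)-3-(tert-butyldimethylsilyloxy)-2-methylprop-1-en-1-yl]-4-methylcyclohex-3-en-1-yl]but-3-en-2-yl}-2-methylpropane-2-sulfinamide | CC1=C[C@@H](/C=C(\C)CO[Si](C)(C)C(C)(C)C)[C@@H]([C@](C)(N[S@@](=O)C(C)(C)C)C=C)CC1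
F5 | step 10 | allylic alcohol of the vinyl series | CC1=C[C@@H](/C=C(\C)CO)[C@@H]([C@](C)(N[S@@](=O)C(C)(C)C)C=C)CC1
F6 | step 10 | allylic mesylate of the vinyl series | CC1=C[C@@H](/C=C(\C)COS(C)(=O)=O)[C@@H]([C@](C)(N[S@@](=O)C(C)(C)C)C=C)CC1
F7 | step 10 | allylic bromide of the vinyl series | CC1=C[C@@H](/C=C(\C)CBr)[C@@H]([C@](C)(N[S@@](=O)C(C)(C)C)C=C)CC1
F8 | step 10 | alkylated β-keto ester of the vinyl series (both C7 epimers) | CC1=C[C@@H](/C=C(\C)CC(C(=O)OC(C)(C)C)C(=O)C(C)(C)NC(=O)OC(C)(C)C)[C@@H]([C@](C)(N[S@@](=O)C(C)(C)C)C=C)CC1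
F9 | step 10 | β-keto acid bis(ammonium chloride) of the vinyl series | CC1=C[C@@H](/C=C(\C)CC(C(=O)O)C(=O)C(C)(C)N)[C@@H]([C@](C)(N)C=C)CC1.Cl.Cl
F10 | step 10 | diamine dihydrochloride of the vinyl series | CC1=C[C@@H](/C=C(\C)CCC(=O)C(C)(C)N)[C@@H]([C@](C)(N)C=C)CC1.Cl.Cl
F11 | step 10 | keto bis-formamide of the vinyl series | CC1=C[C@@H](/C=C(\C)CCC(=O)C(C)(C)NC=O)[C@@H]([C@](C)(NC=O)C=C)CC1
F12 | step 10 | (8R)-hydroxy bis-formamide of the vinyl series | CC1=C[C@@H](/C=C(\C)CC[C@@H](O)C(C)(C)NC=O)[C@@H]([C@](C)(NC=O)C=C)CC1
F13 | step 16 | tert-butyl [2-methyl-3-oxo-4-(phenylsulfonyl)butan-2-yl]carbamate | CC(C)(C)OC(=O)NC(C)(C)C(=O)CS(=O)(=O)c1ccccc1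
F14 | step 16 | tert-butyl [(3S)-3-hydroxy-2-methyl-4-(phenylsulfonyl)butan-2-yl]carbamate | CC(C)(C)OC(=O)NC(C)(C)[C@H](O)CS(=O)(=O)c1ccccc1
F15 | step 16 | C7-phenylsulfonyl (8S)-hydroxy carbamate from 20 and F14 (both C7 epimers) | CC1=C[C@@H](/C=C(\C)CC([C@@H](O)C(C)(C)NC(=O)OC(C)(C)C)S(=O)(=O)c2ccccc2)[C@@H]([C@](C)(N[S@@](=O)C(C)(C)C)CC(=O)OC)CC1
F16 | step 16 | methyl (3R)-3-[(1S,2S)-2-{(1E,5R)-6-[(tert-butoxycarbonyl)amino]-5-hydroxy-2,6-dimethylhept-1-en-1-yl}-4-methylcyclohex-3-en-1-yl]-3-{[(S)-tert-butylsulfinyl]amino}butanoate | CC1=C[C@@H](/C=C(\C)CC[C@@H](O)C(C)(C)NC(=O)OC(C)(C)C)[C@@H]([C@](C)(N[S@@](=O)C(C)(C)C)CC(=O)OC)CC1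
F17 | step 16 | methyl (3R)-3-amino-3-[(1S,2S)-2-[(1E,5R)-6-amino-5-hydroxy-2,6-dimethylhept-1-en-1-yl]-4-methylcyclohex-3-en-1-yl]butanoate dihydrochloride | CC1=C[C@@H](/C=C(\C)CC[C@@H](O)C(C)(C)N)[C@@H]([C@](C)(N)CC(=O)OC)CC1.Cl.Cl
F18 | step 7 | (1S,2S)-2-[(1E)-3-(tert-butyldimethylsilyloxy)-2-methylprop-1-en-1-yl]-4-methylcyclohex-3-ene-1-carboxylic acid | CC1=C[C@@H](/C=C(\C)CO[Si](C)(C)C(C)(C)C)[C@@H](C(=O)O)CC1
A1 | alternative 1 | N-(1-methyl-4-oxocyclohexa-2,5-dien-1-yl)acetamide | CC(=O)NC1(C)C=CC(=O)C=C1
A2 | alternative 1 | (1E)-1-methoxy-2-methyl-3-(trimethylsilyloxy)buta-1,3-diene | CO/C=C(\C)C(=C)O[Si](C)(C)C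
A3 | alternative 1 | cis-fused acetamido octalin dione with the ring A alkene in place | CC1=C[C@H]2C(=O)C=C[C@@](C)(NC(C)=O)[C@H]2CC1=O
A4 | alternative 2 | (2Z,7Z)-4-[(2S,5R)-5-(2-azidopropan-2-yl)-2-methyloxolan-2-yl]-1,7-dimethylcyclodeca-2,7-dien-1-ol | CC1(O)/C=C\[C@H]([C@]2(C)CC[C@H](C(C)(C)N=[N+]=[N-])O2)CC/C(C)=C\CC1
A5 | alternative 2 | bis-azide with the complete ring system | CC1=C[C@H]2[C@H]([C@]3(C)CC[C@H](C(C)(C)N=[N+]=[N-])O3)CC[C@@](C)(N=[N+]=[N-])[C@H]2CC1
A6 | alternative 3 | N-(4-methoxybenzyl) imine of the cis-hydrindane α-hydroxy methyl ketone | CC1=C[C@H]2[C@H]([C@]3(C)CC[C@H](C(C)(C)NC=O)O3)C[C@](O)(/C(C)=N/Cc4ccc(OC)cc4)[C@H]2CC1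
A7 | alternative 3 | cis-decalin α-(4-methoxybenzylamino) ketone | CC1=C[C@H]2[C@H]([C@]3(C)CC[C@H](C(C)(C)NC=O)O3)CC(=O)[C@@](C)(NCc4ccc(OC)cc4)[C@H]2CC1
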